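**Retrosynthetic overview**

1. The plan rests on one feature: both oxygen-bearing stereocentres, ring carbinol C1 and chain carbinol C10, sit next to a methylidene carbon (C7=C14 and C11=C12). Each allylic alcohol is therefore a masked α-hydroxy ketone, and both 1,1-disubstituted alkenes are cut last and together, back to the bis(α-silyloxy) 1,5-diketone 21.
2. The C3–Br/C4–Cl pair of 21 is traced to the ring alkene of hydroxy diketone 17 by a relay through the C1 hydroxyl: bromoetherification to a 7-oxabicyclo[2.2.1]heptane (18), then chloride opening of the bridge at C4 with retention.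
3. The C7–C8 bond is cut to aldehyde 7 (ring plus C7) and alkyllithium 13 (C8–C11 and C13). C1 comes from a Sharpless epoxidation and hydride opening, C10 from (R)-α-hydroxy-γ-butyrolactone, and the C11 ketone from Wacker oxidation of a vinyl group.
4. Ring order: the cyclohexane ring is not built but taken from 4-methylbenzyl alcohol by Birch reduction. The only ring closed on the way is the temporary C1–O–C4 bridge (step 13), which is opened again in step 14; the key step closes no ring.

Key step: step 16

Remark: atom labels follow bisabolane numbering. Ring: C1 (carbinol), C2, C3 (CHBr), C4 (CCl, methyl C15), C5, C6. Chain: C7 (=C14), C8, C9, C10 (carbinol), C11 (=C12), C13 (methyl). The C1 triethylsilyl group is put on only after halogenation, because the free C1 hydroxyl is needed for the halogen relay. TBS = tert-butyldimethylsilyl, TBHP = tert-butyl hydroperoxide, NBS = N-bromosuccinimide, IBX = 2-iodoxybenzoic acid.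

**Route**

Step 1
Reactants: 1 (4-methylphenyl)methanol
Product: 2 (4-methylcyclohexa-1,4-dien-1-yl)methanol
Conditions: n-BuLi (1.0 equiv), THF, −78 °C; Li, NH3 (l), t-BuOH, −78 °C; NH4Cl
Reagents that add atoms: none
Why: Birch reduction of a 1,4-dialkylbenzene should protonate the two unsubstituted positions para to one another, so both substituted carbons stay olefinic and one 1,4-diene results, while the benzylic C–O bond is kept because the hydroxyl is present as its lithium alkoxide; no stereocentre is formed.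

Step 2
Reactants: 2 (4-methylcyclohexa-1,4-dien-1-yl)methanol
Product: 3 [(1S,6S)-4-methyl-7-oxabicyclo[4.1.0]hept-3-en-1-yl]methanol
Conditions: Ti(OiPr)4 (10 mol%), L-(+)-diethyl tartrate (12 mol%), TBHP (anhydrous), 4 Å molecular sieves, CH2Cl2, −20 °C
Reagents that add atoms: tert-butyl hydroperoxide, CC(C)(C)OO
Why: In this Sharpless asymmetric epoxidation only the allylic C1=C6 alkene is bound to titanium through the alkoxide, and L-(+)-tartrate should deliver oxygen to the face that gives the (1S,6S)-epoxide, which sets the C1 configuration of the target, while the remote C3=C4 alkene is not touched.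

Step 3
Reactants: 3 [(1S,6S)-4-methyl-7-oxabicyclo[4.1.0]hept-3-en-1-yl]methanol
Product: 4 (1S)-1-(hydroxymethyl)-4-methylcyclohex-3-en-1-ol
Conditions: LiAlH4, THF, 0 °C to rt; H2O, aq. NaOH
Reagents that add atoms: none
Why: In this hydride opening of a 2,3-epoxy alcohol, LiAlH4 should attack the secondary epoxide carbon C6 in SN2 fashion because the fully substituted C1 is blocked, so the C1–O bond and its configuration are kept and the tertiary 1,2-diol results.

Step 4
Reactants: 4 (1S)-1-(hydroxymethyl)-4-methylcyclohex-3-en-1-ol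
Product: 6 trimethyl{[(1S)-4-methyl-1-(trimethylsilyloxy)cyclohex-3-en-1-yl]methoxy}silane, via primary mono-silyl ether 5 (not isolated)
Conditions: Me3SiCl (2.5 equiv), imidazole, DMF, 0 °C to rt
Reagents that add atoms: chlorotrimethylsilane, C[Si](C)(C)Cl
Why: Imidazole-promoted silylation with the small trimethylsilyl group should cover first the primary and then the hindered tertiary hydroxyl, with no change at C1.

Step 5
Reactants: 6 trimethyl{[(1S)-4-methyl-1-(trimethylsilyloxy)cyclohex-3-en-1-yl]methoxy}silane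
Product: 7 (1S)-4-methyl-1-(trimethylsilyloxy)cyclohex-3-ene-1-carbaldehyde
Conditions: (COCl)2, DMSO, CH2Cl2, −78 to −30 °C; Et3N, −78 °C to rt
Reagents that add atoms: none
Why: Under Swern conditions the chlorosulfonium reagent should cleave and oxidise the primary trimethylsilyl ether much faster than the hindered tertiary one, giving the non-enolisable α-silyloxy aldehyde with no risk to the quaternary C1 centre.

Step 6
Reactants: 8 (3R)-3-hydroxyoxolan-2-one
Product: 9 (3R)-3-(tert-butyldimethylsilyloxy)oxolan-2-one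
Conditions: TBSCl, imidazole, DMF, rt
Reagents that add atoms: tert-butyldimethylsilyl chloride, CC(C)(C)[Si](C)(C)Cl
Why: Standard silylation of the secondary hydroxyl should proceed without touching the stereocentre that becomes C10, which comes from the chiral pool.

Step 7
Reactants: 9 (3R)-3-(tert-butyldimethylsilyloxy)oxolan-2-one
Product: 10 (3R)-3-(tert-butyldimethylsilyloxy)oxolan-2-ol
Conditions: i-Bu2AlH (1.1 equiv), CH2Cl2, −78 °C; aq. potassium sodium tartrate
Reagents that add atoms: none
Why: Partial reduction of the lactone should stop at the lactol because the tetrahedral aluminium hemiacetal is stable at −78 °C and is only released on work-up.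

Step 8
Reactants: 10 (3R)-3-(tert-butyldimethylsilyloxy)oxolan-2-ol
Product: 11 (3R)-3-(tert-butyldimethylsilyloxy)pent-4-en-1-ol
Conditions: Ph3PCH3Br, KOtBu, THF, 0 °C; then 10, 0 °C to rt
Reagents that add atoms: methyltriphenylphosphonium bromide, C[P+](c1ccccc1)(c1ccccc1)c1ccccc1.[Br-]
Why: Wittig methylenation of the open hydroxy-aldehyde form of the lactol with the non-stabilised ylide adds C13 and should be fast enough at 0 °C to outrun epimerisation at C10 and silyl migration to the freed primary alkoxide.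

Step 9
Reactants: 11 (3R)-3-(tert-butyldimethylsilyloxy)pent-4-en-1-ol
Product: 12 tert-butyl{[(3R)-5-iodopent-1-en-3-yl]oxy}dimethylsilane
Conditions: I2, PPh3, imidazole, CH2Cl2, 0 °C to rt
Reagents that add atoms: iodine, II
Why: In this Appel-type iodination the primary alcohol is activated as its alkoxyphosphonium salt and displaced by iodide in SN2 fashion, leaving the allylic silyl ether alone.

Step 10
Reactants: 12 tert-butyl{[(3R)-5-iodopent-1-en-3-yl]oxy}dimethylsilane; 7 (1S)-4-methyl-1-(trimethylsilyloxy)cyclohex-3-ene-1-carbaldehyde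
Product: 15 (1S)-1-[(4R)-4-(tert-butyldimethylsilyloxy)-1-hydroxyhex-5-en-1-yl]-4-methylcyclohex-3-en-1-ol, via alkyllithium 13 (not isolated), via lithium alkoxide adduct 14 (not isolated)
Conditions: 12 (1.3 equiv), t-BuLi (2.1 equiv per 12), Et2O, −78 °C; 7, −78 °C; citric acid, MeOH, −78 °C to rt
Reagents that add atoms: none
Why: Lithium–iodine exchange should give the primary alkyllithium at −78 °C without retro-Brook silyl migration, its 1,2-addition to the non-enolisable aldehyde forms the C7–C8 bond, and citric acid in methanol then removes the trimethylsilyl group (wherever it sits after a possible 1,2-shift) but not the TBS ether; the new C7 carbinol centre forms without control and is erased in step 11.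

Step 11
Reactants: 15 (1S)-1-[(4R)-4-(tert-butyldimethylsilyloxy)-1-hydroxyhex-5-en-1-yl]-4-methylcyclohex-3-en-1-ol
Product: 16 (4R)-4-(tert-butyldimethylsilyloxy)-1-[(1S)-1-hydroxy-4-methylcyclohex-3-en-1-yl]hex-5-en-1-one
Conditions: IBX, DMSO, rt
Reagents that add atoms: none
Why: This hypervalent iodine oxidation should take the secondary alcohol of the 1,2-diol to the α-ketol without C–C cleavage, the tertiary hydroxyl cannot be oxidised, and the uncontrolled C7 centre disappears.

Step 12
Reactants: 16 (4R)-4-(tert-butyldimethylsilyloxy)-1-[(1S)-1-hydroxy-4-methylcyclohex-3-en-1-yl]hex-5-en-1-one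
Product: 17 (4R)-4-(tert-butyldimethylsilyloxy)-1-[(1S)-1-hydroxy-4-methylcyclohex-3-en-1-yl]hexane-1,5-dione
Conditions: PdCl2[2-(4,5-dihydro-1,3-oxazol-2-yl)quinoline] (5 mol%), AgSbF6 (12 mol%), aq. TBHP, CH2Cl2, 0 °C to rt
Reagents that add atoms: tert-butyl hydroperoxide, CC(C)(C)OO
Why: This peroxide-driven Wacker-type oxidation with a cationic divalent palladium catalyst carrying a quinoline–oxazoline ligand should oxidise the terminal vinyl group with Markovnikov selectivity to the C11 methyl ketone even next to the silyloxy group, without epimerisation at C10 and without reaction of the trisubstituted ring alkene.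

Step 13
Reactants: 17 (4R)-4-(tert-butyldimethylsilyloxy)-1-[(1S)-1-hydroxy-4-methylcyclohex-3-en-1-yl]hexane-1,5-dione
Product: 18 (4R)-1-[(1S,3R,4R)-3-bromo-4-methyl-7-oxabicyclo[2.2.1]heptan-1-yl]-4-(tert-butyldimethylsilyloxy)hexane-1,5-dione
Conditions: NBS (1.1 equiv), CH2Cl2, 0 °C, dark
Reagents that add atoms: N-bromosuccinimide, O=C1CCC(=O)N1Br
Why: In this transannular bromoetherification (known for 4-hydroxy-1-methylcyclohexenes going to 7-oxabicyclo[2.2.1]heptanes) bromonium ions form reversibly on both faces of C3=C4, but only the one anti to the C1 hydroxyl can be opened by that hydroxyl at the tertiary C4 through a boat, so bromine at C3 ends up trans to the C1 oxygen (3R) and the new C4–O bond cis to it.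

Step 14
Reactants: 18 (4R)-1-[(1S,3R,4R)-3-bromo-4-methyl-7-oxabicyclo[2.2.1]heptan-1-yl]-4-(tert-butyldimethylsilyloxy)hexane-1,5-dione
Product: 20 (4R)-1-[(1S,3R,4R)-3-bromo-4-chloro-1-hydroxy-4-methylcyclohexyl]-4-(tert-butyldimethylsilyloxy)hexane-1,5-dione, via titanium alkoxide 19 (not isolated)
Conditions: TiCl4 (2.2 equiv), CH2Cl2, −78 to −40 °C; aq. NaHCO3
Reagents that add atoms: titanium tetrachloride, Cl[Ti](Cl)(Cl)Cl
Why: Proposed new method: TiCl4 should chelate the C7 carbonyl and the bridging oxygen and ionise the tertiary C4–O bond (the C1–O bond cannot ionise next to the carbonyl) with help from the antiperiplanar endo bromine, which reverses step 13 and regenerates the bromonium ion, and chloride is then passed from the titanium ate complex to C4 on the face the oxygen has just left, anti to bromine, so that C4 is substituted with retention (4R, chlorine cis to the C1 oxygen and trans to bromine); the closest known reaction types are the cleavage of cineole-type bridged tertiary ethers by Lewis acids or hydrogen halides and the retentive substitution of β-bromo alcohols through bromonium ions.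

Step 15
Reactants: 20 (4R)-1-[(1S,3R,4R)-3-bromo-4-chloro-1-hydroxy-4-methylcyclohexyl]-4-(tert-butyldimethylsilyloxy)hexane-1,5-dione
Product: 21 (4R)-1-[(1S,3R,4R)-3-bromo-4-chloro-4-methyl-1-(triethylsilyloxy)cyclohexyl]-4-(tert-butyldimethylsilyloxy)hexane-1,5-dione
Conditions: Et3SiOTf, 2,6-lutidine, CH2Cl2, −78 to −20 °C
Reagents that add atoms: triethylsilyl trifluoromethanesulfonate, CC[Si](CC)(CC)OS(=O)(=O)C(F)(F)F
Why: Silylation with a silyl triflate and a hindered pyridine base is the usual way to protect a hindered tertiary alcohol, and at low temperature the ketones should not be turned into silyl enol ethers, so C10 is not put at risk.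

Step 16
Reactants: 21 (4R)-1-[(1S,3R,4R)-3-bromo-4-chloro-4-methyl-1-(triethylsilyloxy)cyclohexyl]-4-(tert-butyldimethylsilyloxy)hexane-1,5-dione
Product: 23 {[(1S,3R,4R)-3-bromo-1-[(5R)-5-(tert-butyldimethylsilyloxy)-6-methylhepta-1,6-dien-2-yl]-4-chloro-4-methylcyclohexyl]oxy}triethylsilane, via mono-methylenated ketone 22 (not isolated)
Conditions: Cp2Ti(μ-Cl)(μ-CH2)AlMe2 (4 equiv), pyridine, THF/toluene, −40 °C to rt; aq. NaHCO3
Reagents that add atoms: Cp2Ti(μ-Cl)(μ-CH2)AlMe2 (Tebbe reagent), C[Al-]1(C)C[Ti]([Cl+]1)(C1C=CC=C1)C1C=CC=C1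
Why: Pyridine opens the reagent to the titanium methylidene Cp2Ti=CH2, which adds across each C=O bond in a [2+2] cycloaddition; the oxatitanacyclobutane then cycloreverts to the C=CH2 unit and Cp2Ti=O, so the C11=C12 bond (methyl ketone, first) and the C7=C14 bond (hindered ketone, second, via 22) both form in one operation. The closest known reaction type is the Tebbe methylenation of hindered, enolisable α-alkoxy and α-silyloxy ketones. No ring is closed and no stereocentre is formed; the four existing centres are only carried through. The step needs chemoselectivity for the two carbonyl groups over the secondary bromide and the tertiary chloride, and it must not enolise the C11 ketone toward C10. The non-basic, oxophilic titanium carbene should provide both, and pyridine ties up the Me2AlCl by-product so that it cannot ionise the tertiary chloride or the tertiary silyl ether. The excess of reagent and the warming to room temperature are meant to drive the slower second methylenation at C7, which is flanked by the quaternary C1.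

Step 17
Reactants: 23 {[(1S,3R,4R)-3-bromo-1-[(5R)-5-(tert-butyldimethylsilyloxy)-6-methylhepta-1,6-dien-2-yl]-4-chloro-4-methylcyclohexyl]oxy}triethylsilane
Product: 25 (1S,3R,4R)-3-bromo-4-chloro-1-[(5R)-5-hydroxy-6-methylhepta-1,6-dien-2-yl]-4-methylcyclohexan-1-ol, via mono-silyl ether 24 (not isolated)
Conditions: HF·pyridine, pyridine, THF, 0 °C to rt
Reagents that add atoms: none
Why: Buffered fluoride desilylation should remove the triethylsilyl ether first and then the TBS ether, and being non-basic it should neither eliminate HBr or HCl nor ionise the tertiary allylic alcohol.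

**Compound list**

1 | (4-methylphenyl)methanol (4-methylbenzyl alcohol) | Cc1ccc(CO)cc1 | starting material
2 | (4-methylcyclohexa-1,4-dien-1-yl)methanol | CC1=CCC(CO)=CC1 | intermediate
3 | [(1S,6S)-4-methyl-7-oxabicyclo[4.1.0]hept-3-en-1-yl]methanol | OC[C@]12O[C@H]1CC(C)=CC2 | intermediate
4 | (1S)-1-(hydroxymethyl)-4-methylcyclohex-3-en-1-ol | OC[C@]1(O)CCC(C)=CC1 | intermediate
5 | (1S)-4-methyl-1-[(trimethylsilyloxy)methyl]cyclohex-3-en-1-ol | C[Si](C)(C)OC[C@]1(O)CCC(C)=CC1 | intermediate (not isolated)
6 | trimethyl{[(1S)-4-methyl-1-(trimethylsilyloxy)cyclohex-3-en-1-yl]methoxy}silane | C[Si](C)(C)OC[C@]1(O[Si](C)(C)C)CCC(C)=CC1 | intermediate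
7 | (1S)-4-methyl-1-(trimethylsilyloxy)cyclohex-3-ene-1-carbaldehyde | O=C[C@]1(O[Si](C)(C)C)CCC(C)=CC1 | intermediate
8 | (3R)-3-hydroxyoxolan-2-one ((R)-α-hydroxy-γ-butyrolactone) | O=C1[C@H](O)CCO1 | starting material
9 | (3R)-3-(tert-butyldimethylsilyloxy)oxolan-2-one | O=C1[C@H](O[Si](C)(C)C(C)(C)C)CCO1 | intermediate
10 | (3R)-3-(tert-butyldimethylsilyloxy)oxolan-2-ol (both anomers) | OC1[C@H](O[Si](C)(C)C(C)(C)C)CCO1 | intermediate
11 | (3R)-3-(tert-butyldimethylsilyloxy)pent-4-en-1-ol | C=C[C@H](O[Si](C)(C)C(C)(C)C)CCO | intermediate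
12 | tert-butyl{[(3R)-5-iodopent-1-en-3-yl]oxy}dimethylsilane | C=C[C@H](O[Si](C)(C)C(C)(C)C)CCI | intermediate
13 | [(3R)-3-(tert-butyldimethylsilyloxy)pent-4-en-1-yl]lithium | C=C[C@H](O[Si](C)(C)C(C)(C)C)CC[Li] | intermediate (not isolated)
14 | lithium (4R)-4-(tert-butyldimethylsilyloxy)-1-[(1S)-4-methyl-1-(trimethylsilyloxy)cyclohex-3-en-1-yl]hex-5-en-1-olate (both C7 epimers) | C=C[C@H](O[Si](C)(C)C(C)(C)C)CCC(O[Li])[C@]1(O[Si](C)(C)C)CCC(C)=CC1 | intermediate (not isolated)
15 | (1S)-1-[(4R)-4-(tert-butyldimethylsilyloxy)-1-hydroxyhex-5-en-1-yl]-4-methylcyclohex-3-en-1-ol (both C7 epimers) | C=C[C@H](O[Si](C)(C)C(C)(C)C)CCC(O)[C@]1(O)CCC(C)=CC1 | intermediate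
16 | (4R)-4-(tert-butyldimethylsilyloxy)-1-[(1S)-1-hydroxy-4-methylcyclohex-3-en-1-yl]hex-5-en-1-one | C=C[C@H](O[Si](C)(C)C(C)(C)C)CCC(=O)[C@]1(O)CCC(C)=CC1 | intermediate
17 | (4R)-4-(tert-butyldimethylsilyloxy)-1-[(1S)-1-hydroxy-4-methylcyclohex-3-en-1-yl]hexane-1,5-dione | CC(=O)[C@H](O[Si](C)(C)C(C)(C)C)CCC(=O)[C@]1(O)CCC(C)=CC1 | intermediate
18 | (4R)-1-[(1S,3R,4R)-3-bromo-4-methyl-7-oxabicyclo[2.2.1]heptan-1-yl]-4-(tert-butyldimethylsilyloxy)hexane-1,5-dione | CC(=O)[C@H](O[Si](C)(C)C(C)(C)C)CCC(=O)[C@]1(O2)CC[C@]2(C)[C@H](Br)C1 | intermediate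
19 | trichlorotitanium alkoxide of 20 | CC(=O)[C@H](O[Si](C)(C)C(C)(C)C)CCC(=O)[C@]1(O[Ti](Cl)(Cl)Cl)CC[C@@](C)(Cl)[C@H](Br)C1 | intermediate (not isolated)
20 | (4R)-1-[(1S,3R,4R)-3-bromo-4-chloro-1-hydroxy-4-methylcyclohexyl]-4-(tert-butyldimethylsilyloxy)hexane-1,5-dione | CC(=O)[C@H](O[Si](C)(C)C(C)(C)C)CCC(=O)[C@]1(O)CC[C@@](C)(Cl)[C@H](Br)C1 | intermediate
21 | (4R)-1-[(1S,3R,4R)-3-bromo-4-chloro-4-methyl-1-(triethylsilyloxy)cyclohexyl]-4-(tert-butyldimethylsilyloxy)hexane-1,5-dione | CC(=O)[C@H](O[Si](C)(C)C(C)(C)C)CCC(=O)[C@]1(O[Si](CC)(CC)CC)CC[C@@](C)(Cl)[C@H](Br)C1 | intermediate (key-step precursor)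
22 | (4R)-1-[(1S,3R,4R)-3-bromo-4-chloro-4-methyl-1-(triethylsilyloxy)cyclohexyl]-4-(tert-butyldimethylsilyloxy)-5-methylhex-5-en-1-one | C=C(C)[C@H](O[Si](C)(C)C(C)(C)C)CCC(=O)[C@]1(O[Si](CC)(CC)CC)CC[C@@](C)(Cl)[C@H](Br)C1 | intermediate (not isolated)
23 | {[(1S,3R,4R)-3-bromo-1-[(5R)-5-(tert-butyldimethylsilyloxy)-6-methylhepta-1,6-dien-2-yl]-4-chloro-4-methylcyclohexyl]oxy}triethylsilane | C=C(C)[C@H](O[Si](C)(C)C(C)(C)C)CCC(=C)[C@]1(O[Si](CC)(CC)CC)CC[C@@](C)(Cl)[C@H](Br)C1 | intermediate (key-step product)
24 | (1S,3R,4R)-3-bromo-1-[(5R)-5-(tert-butyldimethylsilyloxy)-6-methylhepta-1,6-dien-2-yl]-4-chloro-4-methylcyclohexan-1-ol | C=C(C)[C@H](O[Si](C)(C)C(C)(C)C)CCC(=C)[C@]1(O)CC[C@@](C)(Cl)[C@H](Br)C1 | intermediate (not isolated)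
25 | (1S,3R,4R)-3-bromo-4-chloro-1-[(5R)-5-hydroxy-6-methylhepta-1,6-dien-2-yl]-4-methylcyclohexan-1-ol | C=C(C)[C@H](O)CCC(=C)[C@]1(O)CC[C@@](C)(Cl)[C@H](Br)C1 | target

**Step count**

Total: 17 steps. Longest linear sequence: 13 steps (steps 1–5, then 10–17). The side branch is steps 6–9.

**Steps most likely to fail**

1. Step 14 (Proposed new method). Ionisation of the C4–O bond may end in proton loss to an alkene or in return to the bridged ether instead of chloride capture, or the Lewis acid may strip the TBS group. The fallback uses known chemistry, sets out from 17 and comes back at 21. Compound 17 would be silylated (Et3SiOTf, 2,6-lutidine, CH2Cl2, −78 °C) to (4R)-4-(tert-butyldimethylsilyloxy)-1-[(1S)-4-methyl-1-(triethylsilyloxy)cyclohex-3-en-1-yl]hexane-1,5-dione F1. The ring alkene of F1 would then undergo a standard intermolecular anti bromochlorination (NBS, Me3SiCl, CH2Cl2, −78 to 0 °C), which places chlorine at the tertiary C4. This should give 21 together with (4R)-1-[(1S,3S,4S)-3-bromo-4-chloro-4-methyl-1-(triethylsilyloxy)cyclohexyl]-4-(tert-butyldimethylsilyloxy)hexane-1,5-dione F2, from the bromonium ion on the other face. The two would have to be separated by chromatography, because facial selectivity is then under substrate control only and may well favour F2.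

2. Step 13. The C1 hydroxyl, hydrogen-bonded to and deactivated by the adjacent ketone, may trap the bromonium ion too slowly, so that intermolecular capture by succinimide or water takes over. The fallback sets out from 4 and comes back at 18; it closes the oxygen bridge before the chain is attached, where C1–OH is an ordinary tertiary alcohol. Selective silylation of the primary hydroxyl of 4 (Et3SiCl, imidazole, CH2Cl2, −20 °C) would give (1S)-4-methyl-1-[(triethylsilyloxy)methyl]cyclohex-3-en-1-ol F3. NBS would convert it to {[(1S,3R,4R)-3-bromo-4-methyl-7-oxabicyclo[2.2.1]heptan-1-yl]methoxy}triethylsilane F4. Swern oxidation of the primary triethylsilyl ether would give (1S,3R,4R)-3-bromo-4-methyl-7-oxabicyclo[2.2.1]heptane-1-carbaldehyde F5. Addition of alkyllithium 13 at −78 °C would give (4R)-1-[(1S,3R,4R)-3-bromo-4-methyl-7-oxabicyclo[2.2.1]heptan-1-yl]-4-(tert-butyldimethylsilyloxy)hex-5-en-1-ol F6. IBX would give (4R)-1-[(1S,3R,4R)-3-bromo-4-methyl-7-oxabicyclo[2.2.1]heptan-1-yl]-4-(tert-butyldimethylsilyloxy)hex-5-en-1-one F7, and the Wacker conditions of step 12 would give 18. In this variant the bridge also serves as the protecting group of the C1 oxygen during the coupling.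

3. Step 16. Methylenation may stop at 22 because the C7 ketone is flanked by the quaternary silyloxy carbon, or the aluminium by-product may ionise the tertiary chloride. The fallback sets out from 21 and comes back at 25; it replaces the carbene [2+2] pathway by a two-stage Peterson olefination. Addition of Me3SiCH2Li/CeCl3 (THF, −78 °C) to both ketones would give (3R)-6-[(1S,3R,4R)-3-bromo-4-chloro-4-methyl-1-(triethylsilyloxy)cyclohexyl]-3-(tert-butyldimethylsilyloxy)-2-methyl-1,7-bis(trimethylsilyl)heptane-2,6-diol F8 as a mixture of carbinol epimers. Aqueous HF in MeCN would then effect the acid-promoted elimination at both carbinols and remove both silyl ethers, giving 25 directly.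

**Further compounds**

F1 | step 14 | (4R)-4-(tert-butyldimethylsilyloxy)-1-[(1S)-4-methyl-1-(triethylsilyloxy)cyclohex-3-en-1-yl]hexane-1,5-dione | CC(=O)[C@H](O[Si](C)(C)C(C)(C)C)CCC(=O)[C@]1(O[Si](CC)(CC)CC)CCC(C)=CC1
F2 | step 14 | (4R)-1-[(1S,3S,4S)-3-bromo-4-chloro-4-methyl-1-(triethylsilyloxy)cyclohexyl]-4-(tert-butyldimethylsilyloxy)hexane-1,5-dione | CC(=O)[C@H](O[Si](C)(C)C(C)(C)C)CCC(=O)[C@]1(O[Si](CC)(CC)CC)CC[C@](C)(Cl)[C@@H](Br)C1
F3 | step 13 | (1S)-4-methyl-1-[(triethylsilyloxy)methyl]cyclohex-3-en-1-ol | CC[Si](CC)(CC)OC[C@]1(O)CCC(C)=CC1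
F4 | step 13 | {[(1S,3R,4R)-3-bromo-4-methyl-7-oxabicyclo[2.2.1]heptan-1-yl]methoxy}triethylsilane | CC[Si](CC)(CC)OC[C@]1(O2)CC[C@]2(C)[C@H](Br)C1
F5 | step 13 | (1S,3R,4R)-3-bromo-4-methyl-7-oxabicyclo[2.2.1]heptane-1-carbaldehyde | O=C[C@]1(O2)CC[C@]2(C)[C@H](Br)C1
F6 | step 13 | (4R)-1-[(1S,3R,4R)-3-bromo-4-methyl-7-oxabicyclo[2.2.1]heptan-1-yl]-4-(tert-butyldimethylsilyloxy)hex-5-en-1-ol (both carbinol epimers) | C=C[C@H](O[Si](C)(C)C(C)(C)C)CCC(O)[C@]1(O2)CC[C@]2(C)[C@H](Br)C1
F7 | step 13 | (4R)-1-[(1S,3R,4R)-3-bromo-4-methyl-7-oxabicyclo[2.2.1]heptan-1-yl]-4-(tert-butyldimethylsilyloxy)hex-5-en-1-one | C=C[C@H](O[Si](C)(C)C(C)(C)C)CCC(=O)[C@]1(O2)CC[C@]2(C)[C@H](Br)C1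
F8 | step 16 | (3R)-6-[(1S,3R,4R)-3-bromo-4-chloro-4-methyl-1-(triethylsilyloxy)cyclohexyl]-3-(tert-butyldimethylsilyloxy)-2-methyl-1,7-bis(trimethylsilyl)heptane-2,6-diol (carbinol epimers) | C[Si](C)(C)CC(C)(O)[C@H](O[Si](C)(C)C(C)(C)C)CCC(O)(C[Si](C)(C)C)[C@]1(O[Si](CC)(CC)CC)CC[C@@](C)(Cl)[C@H](Br)C1
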